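**Assumption:** the target has no stereocentre and is achiral, so there is no enantiomer to select; the only stereo-element in the route is the E geometry of the enone intermediates, which is removed on hydrogenation.

**Retrosynthetic overview**
1. Target 12 ⇐ one-pot hydrogenation/hydrogenolysis of pentabenzyl bis-chalcone 10 (two C=C saturated, five benzyl ethers removed).
2. 10 ⇐ double Claisen–Schmidt aldol condensation of dialdehyde 6 with two molecules of methyl ketone 8; this forms both Cα–Cβ bonds.
3. 6 ⇐ benzylation and demethylation of 3 ⇐ SNAr diaryl ether formation between vanillin 1 and 4-fluorobenzaldehyde 2; 8 ⇐ 2,4-dihydroxyacetophenone 7.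
4. No ring is formed: ring A comes from 2, ring B from 1 and the two resorcinol rings from 7; the diaryl ether is made first, then the two three-carbon bridges.

**Route**

Step 1
Reactants: 1 vanillin (4-hydroxy-3-methoxybenzaldehyde); 2 4-fluorobenzaldehyde (1.1 equiv)
Product: 3 4-(4-formylphenoxy)-3-methoxybenzaldehyde
Conditions: K2CO3 (1.5 equiv), dry DMSO, N2, 120 °C, 12 h
Reagents that add atoms: none
Why: Nucleophilic aromatic substitution (SNAr, addition–elimination): the para-formyl group activates the C–F bond of 2 toward the vanillin phenoxide and fluoride is the best leaving group, so the diaryl ether forms with the oxygen pattern of ring B already fixed.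

Step 2
Reactants: 3 4-(4-formylphenoxy)-3-methoxybenzaldehyde
Product: 5 4-(4-formylphenoxy)-3-hydroxybenzaldehyde, via aryloxydibromoborane 4 (not isolated)
Conditions: BBr3 (1 M in CH2Cl2, 3 equiv), CH2Cl2, −78 to 0 °C; then ice-water
Reagents that add atoms: none
Why: Lewis-acid aryl methyl ether cleavage: BBr3 complexes the methoxy oxygen and bromide removes the methyl group by SN2 to give 4, which water hydrolyses to the phenol, while the diaryl ether (no sp3 carbon to attack) survives and the aldehydes are released from their boron complexes on work-up.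

Step 3
Reactants: 5 4-(4-formylphenoxy)-3-hydroxybenzaldehyde
Product: 6 3-(benzyloxy)-4-(4-formylphenoxy)benzaldehyde
Conditions: BnBr (1.2 equiv), K2CO3 (1.5 equiv), DMF, rt, 6 h
Reagents that add atoms: benzyl bromide, BrCc1ccccc1
Why: Williamson ether synthesis: the phenoxide is the only nucleophile present and the non-enolisable aldehydes are inert to K2CO3 at room temperature; masking the phenol keeps the aldehyde electrophilic in the base-mediated aldol step.

Step 4
Reactants: 7 2,4-dihydroxyacetophenone
Product: 8 2,4-bis(benzyloxy)acetophenone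
Conditions: BnBr (2.5 equiv), K2CO3 (3 equiv), DMF, 80 °C, 8 h
Reagents that add atoms: benzyl bromide, BrCc1ccccc1
Why: Double Williamson ether synthesis: heating in DMF with excess bromide also alkylates the hydrogen-bonded ortho-hydroxyl, which removes the phenoxide that would slow enolisation and the free ortho-phenol that could close a flavanone later.

Step 5
Reactants: 6 3-(benzyloxy)-4-(4-formylphenoxy)benzaldehyde; 8 2,4-bis(benzyloxy)acetophenone (2.2 equiv)
Product: 10 (E)-3-{4-[2-(benzyloxy)-4-{(E)-3-[2,4-bis(benzyloxy)phenyl]-3-oxoprop-1-enyl}phenoxy]phenyl}-1-[2,4-bis(benzyloxy)phenyl]prop-2-en-1-one (pentabenzyl bis-chalcone), via bis-aldol adduct 9 (not isolated)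
Conditions: KOH (50% aq, 6 equiv), EtOH/THF 2:1, 0 °C to rt, 24–48 h; product filtered or chromatographed
Reagents that add atoms: none
Why: Double Claisen–Schmidt crossed aldol condensation: 8 is the only enolisable partner and 6 has no α-hydrogens, so each enolate adds to an aldehyde and the β-hydroxy ketone arms of 9 lose water by E1cB to the conjugated enones, which form E under thermodynamic control; the carbinol centres of 9 are destroyed, so no stereocentre is carried on.

Step 6
Reactants: 10 pentabenzyl bis-chalcone
Product: 12 target, via its pentabenzyl derivative 11 (not isolated)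
Conditions: H2 (1 atm), 10% Pd/C, THF/MeOH 1:1, rt, 6–12 h, stopped at complete debenzylation (LC–MS)
Reagents that add atoms: none
Why: Heterogeneous catalytic hydrogenation followed by hydrogenolysis: Pd/C saturates the two enone C=C bonds first (giving 11) and then cleaves the five benzylic C–O bonds, while the electron-rich, hydrogen-bonded ortho-hydroxyaryl ketones resist further reduction at 1 atm and room temperature; the target is achiral, so no stereocontrol is needed.

**Compound list**

1 | vanillin (4-hydroxy-3-methoxybenzaldehyde) | COc1cc(C=O)ccc1O | starting material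
2 | 4-fluorobenzaldehyde | O=Cc1ccc(F)cc1 | starting material
3 | 4-(4-formylphenoxy)-3-methoxybenzaldehyde | COc1cc(C=O)ccc1Oc1ccc(C=O)cc1 | intermediate
4 | dibromo[5-formyl-2-(4-formylphenoxy)phenoxy]borane (aryloxydibromoborane, not isolated) | O=Cc1ccc(Oc2ccc(C=O)cc2OB(Br)Br)cc1 | intermediate
5 | 4-(4-formylphenoxy)-3-hydroxybenzaldehyde | O=Cc1ccc(Oc2ccc(C=O)cc2O)cc1 | intermediate
6 | 3-(benzyloxy)-4-(4-formylphenoxy)benzaldehyde | O=Cc1ccc(Oc2ccc(C=O)cc2OCc2ccccc2)cc1 | intermediate
7 | 2,4-dihydroxyacetophenone | CC(=O)c1ccc(O)cc1O | starting material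
8 | 2,4-bis(benzyloxy)acetophenone | CC(=O)c1ccc(OCc2ccccc2)cc1OCc1ccccc1 | intermediate
9 | 3-{4-[2-(benzyloxy)-4-{3-[2,4-bis(benzyloxy)phenyl]-1-hydroxy-3-oxopropyl}phenoxy]phenyl}-1-[2,4-bis(benzyloxy)phenyl]-3-hydroxypropan-1-one (bis-aldol adduct, mixture of diastereomers, not isolated) | O=C(CC(O)c1ccc(Oc2ccc(C(O)CC(=O)c3ccc(OCc4ccccc4)cc3OCc3ccccc3)cc2OCc2ccccc2)cc1)c1ccc(OCc2ccccc2)cc1OCc1ccccc1 | intermediate
10 | (E)-3-{4-[2-(benzyloxy)-4-{(E)-3-[2,4-bis(benzyloxy)phenyl]-3-oxoprop-1-enyl}phenoxy]phenyl}-1-[2,4-bis(benzyloxy)phenyl]prop-2-en-1-one (pentabenzyl bis-chalcone) | O=C(/C=C/c1ccc(Oc2ccc(/C=C/C(=O)c3ccc(OCc4ccccc4)cc3OCc3ccccc3)cc2OCc2ccccc2)cc1)c1ccc(OCc2ccccc2)cc1OCc1ccccc1 | intermediate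
11 | 3-{4-[2-(benzyloxy)-4-{3-[2,4-bis(benzyloxy)phenyl]-3-oxopropyl}phenoxy]phenyl}-1-[2,4-bis(benzyloxy)phenyl]propan-1-one (not isolated) | O=C(CCc1ccc(Oc2ccc(CCC(=O)c3ccc(OCc4ccccc4)cc3OCc3ccccc3)cc2OCc2ccccc2)cc1)c1ccc(OCc2ccccc2)cc1OCc1ccccc1 | intermediate
12 | 1-(2,4-dihydroxyphenyl)-3-{4-[4-[3-(2,4-dihydroxyphenyl)-3-oxopropyl]-2-hydroxyphenoxy]phenyl}propan-1-one | O=C(CCc1ccc(Oc2ccc(CCC(=O)c3ccc(O)cc3O)cc2O)cc1)c1ccc(O)cc1O | target

**Step count:** 6 steps in total. Longest linear sequence: 5 steps (steps 1, 2, 3, 5, 6); step 4 is a one-step side branch that joins at step 5.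

**Three steps most likely to fail, with fallbacks**

Step 2 (BBr3 demethylation in the presence of two aldehydes: risk of benzal bromide formation or incomplete cleavage). The fallback sets out from 3 and comes back at 5. Both aldehydes of 3 are masked with ethylene glycol and catalytic p-TsOH in toluene under Dean–Stark conditions to give 2-{4-[4-(1,3-dioxolan-2-yl)-2-methoxyphenoxy]phenyl}-1,3-dioxolane F1. The methyl ether is then cleaved nucleophilically with NaSEt in DMF at 130 °C (SN2 at the methyl carbon; acetals and the unactivated diaryl ether are base-stable) to give 5-(1,3-dioxolan-2-yl)-2-[4-(1,3-dioxolan-2-yl)phenoxy]phenol F2. Hydrolysis of the acetals with 1 M HCl in THF at room temperature returns 5.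

Step 5 (double Claisen–Schmidt: risk of stalling at the mono-condensed stage, Cannizzaro loss of the dialdehyde, or precipitation of half-reacted material). The fallback sets out from 8 and comes back at 10. Selective α-bromination of 8 with CuBr2 in EtOAc/CHCl3 at reflux gives 1-[2,4-bis(benzyloxy)phenyl]-2-bromoethan-1-one F3. PPh3 in toluene converts it into {2-[2,4-bis(benzyloxy)phenyl]-2-oxoethyl}triphenylphosphonium bromide F4. Aqueous NaOH/CH2Cl2 then gives the stabilised ylide 1-[2,4-bis(benzyloxy)phenyl]-2-(triphenylphosphoranylidene)ethan-1-one F5. A double Wittig olefination of dialdehyde 6 with 2.3 equiv of this ylide in toluene at reflux, under neutral conditions, gives E,E-bis-chalcone 10.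

Step 6 (risk of over-reduction of the aryl ketones, or of stalled removal of five benzyl groups during long exposure to H2/Pd). The fallback sets out from 10 and comes back at 12, separating alkene reduction from deprotection and using no hydrogenolysis. Conjugate reduction of both enones of 10 with catalytic monovalent copper hydride [(Ph3P)CuH]6 and PhSiH3 in toluene at room temperature, followed by fluoride work-up, gives 11, this time isolated. Lewis-acid debenzylation with BCl3 and pentamethylbenzene (cation scavenger) in CH2Cl2 at −78 °C then gives 12. This detour passes only through listed compound 11 and makes no new compound (none F0).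

**Further compounds**

F1 | step 2 | 2-{4-[4-(1,3-dioxolan-2-yl)-2-methoxyphenoxy]phenyl}-1,3-dioxolane | COc1cc(C2OCCO2)ccc1Oc1ccc(C2OCCO2)cc1
F2 | step 2 | 5-(1,3-dioxolan-2-yl)-2-[4-(1,3-dioxolan-2-yl)phenoxy]phenol | Oc1cc(C2OCCO2)ccc1Oc1ccc(C2OCCO2)cc1
F3 | step 5 | 1-[2,4-bis(benzyloxy)phenyl]-2-bromoethan-1-one | O=C(CBr)c1ccc(OCc2ccccc2)cc1OCc1ccccc1
F4 | step 5 | {2-[2,4-bis(benzyloxy)phenyl]-2-oxoethyl}triphenylphosphonium bromide | [Br-].O=C(C[P+](c1ccccc1)(c1ccccc1)c1ccccc1)c1ccc(OCc2ccccc2)cc1OCc1ccccc1
F5 | step 5 | 1-[2,4-bis(benzyloxy)phenyl]-2-(triphenylphosphoranylidene)ethan-1-one | O=C(C=P(c1ccccc1)(c1ccccc1)c1ccccc1)c1ccc(OCc2ccccc2)cc1OCc1ccccc1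
F0 | step 6 | none | none
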